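Ring A of the target, the benzo ring, bears oxygen on both carbons flanking C3a (O1 on C7a, OH on C4), so it is an aromatised cyclohexane-1,3-dione, while C2 and C3 with their aryl groups are the alkene of resveratrol. Everything rests on a formal (3+2) cycloaddition across that alkene: a chiral dirhodium carbenoid, made from a 2-diazocyclohexane-1,3-dione that carries an ester at the future C6, forms C3a–C3, and the resulting benzylic cation is closed by the dione oxygen to form O1–C2. One operation thus gives the trans-2,3-diaryl dihydrofuran ring B and both stereocentres from silylated resveratrol. Aromatisation, ester-to-aldehyde adjustment and desilylation complete the route.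

Key step: step 3

Remark: C6 of compounds 5 to 9 is an inconsequential epimeric centre (left undefined in the SMILES), and the (S)-tert-leucinate catalyst is assumed to give the (2S,3S) series; if the sense of induction is the opposite, the (R)-catalyst is used.

Step 1
Reactants: 1 resveratrol
Product: 2 (E)-3,5,4'-tris(tert-butyldimethylsilyloxy)stilbene
Conditions: TBSCl (3.6 equiv), imidazole (7 equiv), DMF, rt
Reagents that add atoms: tert-butyldimethylsilyl chloride (TBSCl), CC(C)(C)[Si](C)(C)Cl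
Why: Imidazole-mediated silylation of the three phenols (substitution at silicon) removes the O–H groups that would quench the carbenoid, keeps the 4'-oxygen a strong donor for regiocontrol, and gives ethers that survive LiN(iPr)2 and iBu2AlH.

Step 2
Reactants: 3 methyl 3,5-dioxocyclohexane-1-carboxylate
Product: 4 methyl 4-diazo-3,5-dioxocyclohexane-1-carboxylate
Conditions: p-ABSA (1.1 equiv), Et3N (1.2 equiv), MeCN, 0 °C to rt
Reagents that add atoms: 4-acetamidobenzenesulfonyl azide (p-ABSA), CC(=O)Nc1ccc(cc1)S(=O)(=O)N=[N+]=[N-]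
Why: Regitz diazo transfer to the doubly activated C4 methylene of the cyclic 1,3-dione, driven by loss of the sulfonamide.

Step 3
Reactants: 2 (E)-3,5,4'-tris(tert-butyldimethylsilyloxy)stilbene; 4 methyl 4-diazo-3,5-dioxocyclohexane-1-carboxylate
Product: 6 methyl (2S,3S)-3-[3,5-bis(tert-butyldimethylsilyloxy)phenyl]-2-[4-(tert-butyldimethylsilyloxy)phenyl]-4-oxo-2,3,4,5,6,7-hexahydro-1-benzofuran-6-carboxylate (C6 epimers), via benzylic zwitterion 5 (not isolated)
Conditions: Rh2(S-TCPTTL)4 (dirhodium tetrakis[N-tetrachlorophthaloyl-(S)-tert-leucinate], 2 mol %), PhCF3, 60 °C, slow addition of 4 (1.5 equiv)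
Reagents that add atoms: none
Why: Proposed new method: the chiral dirhodium carboxylate converts 4 (loss of N2) into an electrophilic carbenoid at the carbon between the two carbonyls, and the alkene carbon of 2 remote from the 4-silyloxyphenyl ring attacks it inside the chiral ligand pocket to forge C3a–C3, leaving zwitterion 5 (quinoid benzylic cation at C2, dione enolate) that collapses through oxygen to forge O1–C2. The closest known reaction type is the dirhodium-catalysed formal (3+2) "dipolar" cycloaddition of cyclic 2-diazo-1,3-diones with vinyl ethers and styrenes; what is new is high enantiocontrol with a trans-1,2-diarylalkene. Ring B closes by 5-exo-trig capture of the exocyclic quinoid cation by the enolate oxygen (a spirocyclopropane, if formed, would open to the same zwitterion). C3 is set by catalyst control, because the C–C bond forms on the metal-bound carbenoid and is not broken afterwards; C2 is set by substrate control, the cation closing anti to the C3 aryl group, and any cis isomer can equilibrate to trans by reversible C2–O1 ionisation. The step needs regioselectivity (carbon to C3, oxygen to C2), secured by the para-silyloxy donor that stabilises positive charge only at C2, and chemoselectivity for the alkene over the arenes, secured by the bulky silyl ethers flanking the activated ring positions and by slow addition of 4. The C6 epimers are inconsequential because C6 becomes aromatic in step 4.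

Step 4
Reactants: 6 methyl (2S,3S)-3-[3,5-bis(tert-butyldimethylsilyloxy)phenyl]-2-[4-(tert-butyldimethylsilyloxy)phenyl]-4-oxo-2,3,4,5,6,7-hexahydro-1-benzofuran-6-carboxylate
Product: 10 methyl (2S,3S)-3-[3,5-bis(tert-butyldimethylsilyloxy)phenyl]-2-[4-(tert-butyldimethylsilyloxy)phenyl]-4-hydroxy-2,3-dihydro-1-benzofuran-6-carboxylate, via lithium enolate 7 (not isolated), via sulfilimine adduct 8 (not isolated), via dienone tautomer 9 (not isolated)
Conditions: LiN(iPr)2 (1.2 equiv), THF, −78 °C; then PhS(Cl)=NtBu (1.3 equiv), −78 to 0 °C; aq NH4Cl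
Reagents that add atoms: none
Why: Mukaiyama dehydrogenation, in which kinetic enolate 7 attacks sulfur, adduct 8 loses the sulfenamide by syn-elimination and dienone 9 tautomerises to the phenol (an enolate at C6 would converge on the same product); neither C2–H nor C3–H is enolisable, so both stereocentres should be kept.

Step 5
Reactants: 10 methyl (2S,3S)-3-[3,5-bis(tert-butyldimethylsilyloxy)phenyl]-2-[4-(tert-butyldimethylsilyloxy)phenyl]-4-hydroxy-2,3-dihydro-1-benzofuran-6-carboxylate
Product: 11 (2S,3S)-3-[3,5-bis(tert-butyldimethylsilyloxy)phenyl]-2-[4-(tert-butyldimethylsilyloxy)phenyl]-6-(hydroxymethyl)-2,3-dihydro-1-benzofuran-4-ol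
Conditions: iBu2AlH (DIBAL-H, 4 equiv), CH2Cl2, −78 to 0 °C; aq Rochelle salt
Reagents that add atoms: none
Why: Hydride reduction of the aryl ester to the benzylic alcohol, one equivalent of hydride being consumed by the phenol; aryl silyl ethers and the benzylic C2–O1 bond are inert to the reagent at low temperature.

Step 6
Reactants: 11 (2S,3S)-3-[3,5-bis(tert-butyldimethylsilyloxy)phenyl]-2-[4-(tert-butyldimethylsilyloxy)phenyl]-6-(hydroxymethyl)-2,3-dihydro-1-benzofuran-4-ol
Product: 12 (2S,3S)-3-[3,5-bis(tert-butyldimethylsilyloxy)phenyl]-2-[4-(tert-butyldimethylsilyloxy)phenyl]-4-hydroxy-2,3-dihydro-1-benzofuran-6-carbaldehyde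
Conditions: activated MnO2 (15 equiv), CH2Cl2, rt
Reagents that add atoms: none
Why: Selective heterogeneous oxidation of a benzylic alcohol by MnO2, which stops at the aldehyde and should leave the single, electron-poor phenol and the silyl ethers untouched.

Step 7
Reactants: 12 (2S,3S)-3-[3,5-bis(tert-butyldimethylsilyloxy)phenyl]-2-[4-(tert-butyldimethylsilyloxy)phenyl]-4-hydroxy-2,3-dihydro-1-benzofuran-6-carbaldehyde
Product: 13 target
Conditions: Bu4NF (3.3 equiv), AcOH (3.5 equiv), THF, 0 °C to rt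
Reagents that add atoms: none
Why: Fluoride-driven cleavage of the three aryl silyl ethers (Si–F bond formation), buffered by AcOH so that the 4-hydroxyphenyl phenoxide does not open ring B through a quinone methide; C3 cannot epimerise and the trans ring is the thermodynamic isomer.

Compound list

1 | resveratrol, (E)-3,5,4'-trihydroxystilbene | Oc1ccc(/C=C/c2cc(O)cc(O)c2)cc1 | starting material
2 | (E)-3,5,4'-tris(tert-butyldimethylsilyloxy)stilbene | CC(C)(C)[Si](C)(C)Oc1ccc(/C=C/c2cc(O[Si](C)(C)C(C)(C)C)cc(O[Si](C)(C)C(C)(C)C)c2)cc1 | intermediate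
3 | methyl 3,5-dioxocyclohexane-1-carboxylate | COC(=O)C1CC(=O)CC(=O)C1 | starting material
4 | methyl 4-diazo-3,5-dioxocyclohexane-1-carboxylate | COC(=O)C1CC(=O)C(=[N+]=[N-])C(=O)C1 | intermediate
5 | ring-open zwitterion after C3a–C3 bond formation: benzylic cation at C2, dione enolate, drawn without the metal (not isolated) | COC(=O)C1CC(=O)C(=C([O-])C1)[C@H](c1cc(O[Si](C)(C)C(C)(C)C)cc(O[Si](C)(C)C(C)(C)C)c1)[CH+]c1ccc(O[Si](C)(C)C(C)(C)C)cc1 | intermediate
6 | methyl (2S,3S)-3-[3,5-bis(tert-butyldimethylsilyloxy)phenyl]-2-[4-(tert-butyldimethylsilyloxy)phenyl]-4-oxo-2,3,4,5,6,7-hexahydro-1-benzofuran-6-carboxylate, trans, C6 epimers | COC(=O)C1CC(=O)C2=C(C1)O[C@H](c1ccc(O[Si](C)(C)C(C)(C)C)cc1)[C@H]2c1cc(O[Si](C)(C)C(C)(C)C)cc(O[Si](C)(C)C(C)(C)C)c1 | intermediate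
7 | lithium C4–C5 enolate of 6 (not isolated) | [Li+].COC(=O)C1C=C([O-])C2=C(C1)O[C@H](c1ccc(O[Si](C)(C)C(C)(C)C)cc1)[C@H]2c1cc(O[Si](C)(C)C(C)(C)C)cc(O[Si](C)(C)C(C)(C)C)c1 | intermediate
8 | C5 S-phenyl-N-tert-butylsulfilimine adduct of 6 (not isolated) | COC(=O)C1C(S(=NC(C)(C)C)c3ccccc3)C(=O)C2=C(C1)O[C@H](c1ccc(O[Si](C)(C)C(C)(C)C)cc1)[C@H]2c1cc(O[Si](C)(C)C(C)(C)C)cc(O[Si](C)(C)C(C)(C)C)c1 | intermediate
9 | methyl (2S,3S)-2,3-diaryl-4-oxo-2,3,4,7-tetrahydro-1-benzofuran-6-carboxylate, the keto tautomer of 10 (not isolated) | COC(=O)C1=CC(=O)C2=C(C1)O[C@H](c1ccc(O[Si](C)(C)C(C)(C)C)cc1)[C@H]2c1cc(O[Si](C)(C)C(C)(C)C)cc(O[Si](C)(C)C(C)(C)C)c1 | intermediate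
10 | methyl (2S,3S)-3-[3,5-bis(tert-butyldimethylsilyloxy)phenyl]-2-[4-(tert-butyldimethylsilyloxy)phenyl]-4-hydroxy-2,3-dihydro-1-benzofuran-6-carboxylate | COC(=O)c1cc(O)c2c(c1)O[C@H](c1ccc(O[Si](C)(C)C(C)(C)C)cc1)[C@H]2c1cc(O[Si](C)(C)C(C)(C)C)cc(O[Si](C)(C)C(C)(C)C)c1 | intermediate
11 | (2S,3S)-3-[3,5-bis(tert-butyldimethylsilyloxy)phenyl]-2-[4-(tert-butyldimethylsilyloxy)phenyl]-6-(hydroxymethyl)-2,3-dihydro-1-benzofuran-4-ol | OCc1cc(O)c2c(c1)O[C@H](c1ccc(O[Si](C)(C)C(C)(C)C)cc1)[C@H]2c1cc(O[Si](C)(C)C(C)(C)C)cc(O[Si](C)(C)C(C)(C)C)c1 | intermediate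
12 | (2S,3S)-3-[3,5-bis(tert-butyldimethylsilyloxy)phenyl]-2-[4-(tert-butyldimethylsilyloxy)phenyl]-4-hydroxy-2,3-dihydro-1-benzofuran-6-carbaldehyde | O=Cc1cc(O)c2c(c1)O[C@H](c1ccc(O[Si](C)(C)C(C)(C)C)cc1)[C@H]2c1cc(O[Si](C)(C)C(C)(C)C)cc(O[Si](C)(C)C(C)(C)C)c1 | intermediate
13 | (2S,3S)-3-(3,5-dihydroxyphenyl)-4-hydroxy-2-(4-hydroxyphenyl)-2,3-dihydro-1-benzofuran-6-carbaldehyde, trans | O=Cc1cc(O)c2c(c1)O[C@H](c1ccc(O)cc1)[C@H]2c1cc(O)cc(O)c1 | target

Total step count: 7. Longest linear sequence: 6 steps (1 → 2 → 6 → 10 → 11 → 12 → 13; the branch from 3 is equally long).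

Steps most likely to fail

Step 3 (proposed new method). The symmetric diketo carbenoid may discriminate the two faces of the trans-alkene poorly, giving low enantiomeric excess. Capture by a 1,2-disubstituted alkene may also be slow enough for carbenoid dimerisation or attack on the silyloxyarenes to compete. The fallback gives up catalyst control and uses known chemistry only. It sets out from 2 and 3 (no diazo transfer): Mn(OAc)3·2H2O (2.2 equiv) in AcOH at 60 °C, an oxidative radical (3+2) annulation of a 1,3-dione with an aryl alkene, should give the racemic trans adduct F1. Pd-catalysed aerobic dehydrogenation (the conditions given under step 4 below) should give the racemic phenol F2. Acylation with (−)-menthyl chloroformate (pyridine, DMAP, CH2Cl2) gives two diastereomeric carbonates, and the (2S,3S)-menthyl carbonate F3 is separated from the (2R,3R)-menthyl carbonate F4 by chromatography or crystallisation. Treatment of F3 with iBu2AlH under the conditions of step 5 cleaves the carbonate and reduces the ester in one operation, and the route is rejoined at 11.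

Step 4. Deprotonation may take a different course (γ-deprotonation at C7, or base-induced opening of ring B by retro-oxa-Michael elimination), or the sulfenamide elimination and tautomerisation may stall. The fallback replaces stoichiometric enolate chemistry by a catalytic dehydrogenation: from 6, Pd(OCOCF3)2 (5 mol %), 2-(dimethylamino)pyridine (10 mol %), TsOH (20 mol %), O2 (1 atm), DMSO, 80 °C, a palladium-enolate/β-hydride elimination sequence with oxygen as the terminal oxidant, leading directly to 10. It makes no new compound (F0).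

Step 6. The free C4 phenol may undergo oxidative coupling on the MnO2 surface, or conversion may stall. The fallback changes the protecting-group plan: from 10, silylation of the phenol (TBSCl, imidazole, DMF) gives the tetrakis-silyl ester F5; iBu2AlH (CH2Cl2, −78 °C) gives the tetrakis-silyl benzylic alcohol F6; MnO2 (CH2Cl2, rt), now without any free phenol, gives the tetrakis-silyl aldehyde F7; Bu4NF/AcOH (THF, 0 °C) removes all four silyl groups and the route is rejoined at 13.

Further compounds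

F1 | step 3 | racemic methyl trans-3-[3,5-bis(tert-butyldimethylsilyloxy)phenyl]-2-[4-(tert-butyldimethylsilyloxy)phenyl]-4-oxo-2,3,4,5,6,7-hexahydro-1-benzofuran-6-carboxylate (both enantiomers shown) | COC(=O)C1CC(=O)C2=C(C1)O[C@H](c1ccc(O[Si](C)(C)C(C)(C)C)cc1)[C@H]2c1cc(O[Si](C)(C)C(C)(C)C)cc(O[Si](C)(C)C(C)(C)C)c1.COC(=O)C1CC(=O)C2=C(C1)O[C@@H](c1ccc(O[Si](C)(C)C(C)(C)C)cc1)[C@@H]2c1cc(O[Si](C)(C)C(C)(C)C)cc(O[Si](C)(C)C(C)(C)C)c1
F2 | step 3 | racemic methyl trans-3-[3,5-bis(tert-butyldimethylsilyloxy)phenyl]-2-[4-(tert-butyldimethylsilyloxy)phenyl]-4-hydroxy-2,3-dihydro-1-benzofuran-6-carboxylate (both enantiomers shown) | COC(=O)c1cc(O)c2c(c1)O[C@H](c1ccc(O[Si](C)(C)C(C)(C)C)cc1)[C@H]2c1cc(O[Si](C)(C)C(C)(C)C)cc(O[Si](C)(C)C(C)(C)C)c1.COC(=O)c1cc(O)c2c(c1)O[C@@H](c1ccc(O[Si](C)(C)C(C)(C)C)cc1)[C@@H]2c1cc(O[Si](C)(C)C(C)(C)C)cc(O[Si](C)(C)C(C)(C)C)c1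
F3 | step 3 | (2S,3S)-menthyl carbonate: methyl (2S,3S)-3-[3,5-bis(tert-butyldimethylsilyloxy)phenyl]-2-[4-(tert-butyldimethylsilyloxy)phenyl]-4-[(1R,2S,5R)-menthyloxycarbonyloxy]-2,3-dihydro-1-benzofuran-6-carboxylate | COC(=O)c1cc(OC(=O)O[C@@H]3C[C@H](C)CC[C@H]3C(C)C)c2c(c1)O[C@H](c1ccc(O[Si](C)(C)C(C)(C)C)cc1)[C@H]2c1cc(O[Si](C)(C)C(C)(C)C)cc(O[Si](C)(C)C(C)(C)C)c1
F4 | step 3 | (2R,3R)-menthyl carbonate, the diastereomer that is set aside | COC(=O)c1cc(OC(=O)O[C@@H]3C[C@H](C)CC[C@H]3C(C)C)c2c(c1)O[C@@H](c1ccc(O[Si](C)(C)C(C)(C)C)cc1)[C@@H]2c1cc(O[Si](C)(C)C(C)(C)C)cc(O[Si](C)(C)C(C)(C)C)c1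
F0 | step 4 | none | none
F5 | step 6 | methyl (2S,3S)-3-[3,5-bis(tert-butyldimethylsilyloxy)phenyl]-4-(tert-butyldimethylsilyloxy)-2-[4-(tert-butyldimethylsilyloxy)phenyl]-2,3-dihydro-1-benzofuran-6-carboxylate | COC(=O)c1cc(O[Si](C)(C)C(C)(C)C)c2c(c1)O[C@H](c1ccc(O[Si](C)(C)C(C)(C)C)cc1)[C@H]2c1cc(O[Si](C)(C)C(C)(C)C)cc(O[Si](C)(C)C(C)(C)C)c1
F6 | step 6 | [(2S,3S)-3-[3,5-bis(tert-butyldimethylsilyloxy)phenyl]-4-(tert-butyldimethylsilyloxy)-2-[4-(tert-butyldimethylsilyloxy)phenyl]-2,3-dihydro-1-benzofuran-6-yl]methanol | OCc1cc(O[Si](C)(C)C(C)(C)C)c2c(c1)O[C@H](c1ccc(O[Si](C)(C)C(C)(C)C)cc1)[C@H]2c1cc(O[Si](C)(C)C(C)(C)C)cc(O[Si](C)(C)C(C)(C)C)c1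
F7 | step 6 | (2S,3S)-3-[3,5-bis(tert-butyldimethylsilyloxy)phenyl]-4-(tert-butyldimethylsilyloxy)-2-[4-(tert-butyldimethylsilyloxy)phenyl]-2,3-dihydro-1-benzofuran-6-carbaldehyde | O=Cc1cc(O[Si](C)(C)C(C)(C)C)c2c(c1)O[C@H](c1ccc(O[Si](C)(C)C(C)(C)C)cc1)[C@H]2c1cc(O[Si](C)(C)C(C)(C)C)cc(O[Si](C)(C)C(C)(C)C)c1
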